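Conventions: atoms carry labdane numbering (ring A: C1–C5, C10; ring B: C5–C10; cyclobutane: C8, C9, C14, C15; ring D: C9, C11–C14; methyls C16 on C13, C17 on C8, C18/C19 on C4, C20 on C10). β is the face of C20. Compound numbers are those of the steps and of the list after them.

Remark on the chemistry: the C6 carbinol configuration in 7 only makes the two C8 series diastereomeric and is destroyed in step 4. The (S)-carbinol expected from the (+)-α-pinene-derived borane is drawn; the antipodal reagent would serve equally.

## Analysis of the target

Compound 19 is a 6-6-4-5 tetracycle: a trans-decalin (rings A and B) whose C8–C9 bond is shared with a cyclobutane, which shares C9–C14 with the cyclopentane ring D; in labdane terms it is an 8,15:9,14-dicyclolabdane, and C9 belongs to three rings. It has seven stereocentres (C5, C6, C8, C9, C10, C13, C14, all S), and C8, C9 and C10 are three contiguous quaternary carbons next to the quaternary C4. C20, C17 and C11 lie on the β-face, whereas H5 and the cyclobutane carbons C14 and C15 lie on the α-face. The C6 acetate is β and axial, enclosed by the β-methyls on C4, C8 and C10; on ring D the hydroxyl sits on the convex face cis to H14 and the C16 methyl on the concave face beside C15. The α-acetoxy ketone is the sensitive unit (epimerisable C6, base-labile and migration-prone acetate), alongside a tertiary alcohol and a strained ring next to the C7 carbonyl. The synthesis is hard because the C9–C10 bond joins two fully substituted carbons in a congested core, and because the C6 oxygen sits on a face that no reagent can reach. The strategy rests on one feature: with the ring B oxygen at C6 instead of C7 and a ketone at C13, C9 and C10 are both β-carbons of enones (C13=O with C14=C9, C6=O with C5=C10). Two carbons of like polarity can then be joined reductively, and the same C6 carbonyl later sets the 6β-oxygen by α-face hydride delivery.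

## Retrosynthetic reasoning

19 back to 15. The C7 ketone of 19 is taken back to the carbinol 18, so that the epimerisable α-acetoxy ketone appears only in the last step. Removing the protecting groups and the acetyl group leads through 17 to the 6β-alcohol 16. Its C6–H bond is the real disconnection: oxygen cannot be brought to the β-face of C6, so the oxygen must already be on C6 as the carbonyl of 15 and hydrogen must arrive from the open α-face.

15 back to 13. The C7–O bond is cut. Forward, the C6 ketone of 13 is enolised toward C7, the only accessible α-position, and oxidised to 14; the configuration at C7 is irrelevant because C7 becomes the ketone. Both hydroxyls are then silylated (15) so that only O6 is acylated later.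

13 back to 11. The C13–O bond and then the C13=C16 bond are cut, via the methylene compound 12. Reagents reach C13 from the convex face, so direct methyl addition to the C13 ketone of 11 would put the methyl where the hydroxyl belongs. Methylenation followed by radical hydration reverses the order in which carbon and oxygen arrive.

11 back to 10 (key disconnection). The C9–C10 bond is cut, with the hydrogens on C5 and C14. This is the one bond between quaternary carbons that is not part of a small ring, and cutting it removes ring B and four stereocentres at once, leaving the bis-enone 10 with C8 as its only stereocentre. Forward, one carbon must change polarity: one-electron reduction of the cyclobutene-fused enone makes C9 a nucleophilic radical that attacks C10.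

10 back to 8. The strained C9=C14 double bond of 10 is unveiled last, by β-elimination of the C9 acetoxy group of 9. The C6 ketone of 9 comes from the carbinol of 8, because a second enone chromophore would not survive the photochemical step and because the carbinol serves as the stereochemical label for C8.

8 back to 2 and 7. The cyclobutane bonds C8–C9 and C14–C15 are cut, a [2+2] disconnection into the enol acetate 2 and the 1,1-disubstituted alkene of 7. The cycloaddition makes the four-membered ring and the quaternary C8 in one step from simple partners, at the price of having to separate the C8 epimers.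

7 back to 3 and 4; 2 back to 1. The C6–C7 bond of 7 is an allylation disconnection to the aldehyde 4 and the methallyl unit of 3, made enantioselective to provide the label. Compound 2 is the O-acetyl derivative of 1.

## Alternatives that were turned down

Alternative 1: The cyclobutane bond C8–C15 is reached by ring contraction. The precursor is the diazo ketone A1, a cyclopentanone homologue with an extra carbonyl carbon between C8 and the diazo-bearing C15; its photochemical Wolff rearrangement in an alcohol moves C8 to C15 and gives the C15 methyl ester A2.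
- For: ring contraction is a dependable way to introduce four-membered-ring strain, and all quaternary centres would be assembled beforehand on an unstrained five-membered ring. On this point it is stronger than the chosen route, which makes the C9–C10 bond on an already strained, crowded substrate.
- Against: in A1, C8 lies between two carbonyls without an α-hydrogen, a 1,3-diketone open to retro-Claisen cleavage by the alcohol. Diazo transfer to C15 needs prior activation. The ester of A2 is surplus and costs a hydrolysis and a radical decarboxylation. A2 has its ring B oxygen at C7, so the C6 oxygen would have to enter on the blocked β-face.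
- Comparison: one carbon is put in and taken out, and A1 itself needs a long linear build-up. The chosen route offers convergence, a cyclobutane made in one early step, and a C6 carbonyl that solves the C6 problem.

Alternative 2: The C13–C14 bond of ring D is cut. The precursor is the ring B-fused cyclobutene A3 with a methyl ketone side chain on C9; a one-electron reductant turns the ketone into a ketyl that adds 5-exo to C14 and gives the 7,13-diol A4.
- For: 5-exo ketyl–olefin cyclisation onto a strained alkene is far better precedented than the chosen key step, and it forms ring D and the tertiary carbinol together. The hydroxyl is expected trans to C15, as required, so C13 is set in one step where the chosen route needs two.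
- Against: the difficulty is moved, not removed. A3 needs a cyclobutene fused across the C8–C9 bond with both carbons quaternary and cis on the α-face, which means a photocycloaddition onto a tetrasubstituted, hindered ring B alkene. A4 again carries oxygen at C7 and none at C6.
- Comparison: the chosen route makes the cyclobutane on an unhindered 1,1-disubstituted alkene and keeps the oxygen where C6 can be controlled.

Alternative 3: The C9–C14 bond and the C13–O bond are cut together. The precursor is the ring B-fused cross-conjugated cycloheptadienone A5; irradiation in aqueous medium joins the β-carbons C9 and C14, and the medium is captured at C13 of the oxyallyl intermediate to give the hydroxy ketone A6.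
- For: on bond count per step it beats the chosen route, since cyclobutane, ring D and the C13 hydroxyl arise in one operation.
- Against: the capture must choose C13 over C11 and the closure must choose the α-face of C9; neither is controlled by anything but the distant C10. The C12 carbonyl of A6 is surplus and sits next to a tertiary hydroxyl, where deoxygenation invites loss of that hydroxyl. A5, a seven-membered dienone fused to a decalin at a quaternary carbon, is itself a long synthesis. C6 is again unoxygenated.
- Comparison: the chosen route is less spectacular in its key step but reaches its precursor in five steps and leaves no surplus functionality.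

Key step: step 6

## Route

Step 1
Reactants: 1 cyclopentane-1,3-dione
Product: 2 3-oxocyclopent-1-en-1-yl acetate
Conditions: AcCl, pyridine, CH2Cl2, 0 °C
Reagents that add atoms: acetyl chloride, CC(=O)Cl
Why: O-Acylation of the enol of a cyclic 1,3-dione; 2 is the enone partner for the photocycloaddition and its acetoxy group is the later leaving group on C9.

Step 2
Reactants: 3 3-chloro-2-methylprop-1-ene; 4 β-cyclocitral (2,6,6-trimethylcyclohex-1-ene-1-carbaldehyde)
Product: 7 (S)-3-methyl-1-(2,6,6-trimethylcyclohex-1-en-1-yl)but-3-en-1-ol, via 2-methylallylmagnesium chloride 5 (not isolated), via B-(2-methylallyl)diisopinocampheylborane 6 (not isolated)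
Conditions: Mg, THF, 0 °C; (−)-Ipc2BOMe, Et2O, −78 °C → rt; 4, −78 °C; NaOH, H2O2
Reagents that add atoms: none
Why: Brown asymmetric allylboration: the Grignard reagent 5 is transmetalated to the chiral allylborane 6, which adds to the aldehyde through a closed six-membered chair transition state in which the isopinocampheyl groups select the aldehyde face and set C6, expected (S). The hindered, non-enolisable aldehyde 4 can only react 1,2.

Step 3
Reactants: 2 3-oxocyclopent-1-en-1-yl acetate; 7 (S)-3-methyl-1-(2,6,6-trimethylcyclohex-1-en-1-yl)but-3-en-1-ol
Product: 8 (6R)-5-acetoxy-6-[(2S)-2-hydroxy-2-(2,6,6-trimethylcyclohex-1-en-1-yl)ethyl]-6-methyl-cis-bicyclo[3.2.0]heptan-2-one (both ring-fusion isomers pooled; the 6R carbon is labdane C8)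
Conditions: hν (350 nm, Pyrex), 2 in excess added in portions, CH2Cl2, −20 °C; preparative HPLC on silica
Reagents that add atoms: none
Why: Enone–alkene [2+2] photocycloaddition through the enone triplet: the 1,1-disubstituted alkene adds head-to-tail, so C8 bonds to the acetoxy-bearing C9 and C15 to C14, and a five-membered enone can only give the cis-fused cyclobutane. C8 forms without control from the remote C6, but C6 makes the two C8 series diastereomeric; the (6R) pair is collected whatever its ring-fusion orientation, which step 5 erases.

Step 4
Reactants: 8 (6R)-photoadduct carbinol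
Product: 9 (6R)-5-acetoxy-6-methyl-6-[2-oxo-2-(2,6,6-trimethylcyclohex-1-en-1-yl)ethyl]-cis-bicyclo[3.2.0]heptan-2-one
Conditions: Dess–Martin periodinane, NaHCO3, CH2Cl2, 0 °C → rt
Reagents that add atoms: none
Why: Dess–Martin oxidation of a hindered allylic secondary alcohol under buffered, non-basic conditions that leave the β-acetoxy ketone intact; C6 has done its work as a label and becomes the carbonyl of the ring A enone.

Step 5
Reactants: 9 (6R)-acetoxy diketone
Product: 10 (6R)-6-methyl-6-[2-oxo-2-(2,6,6-trimethylcyclohex-1-en-1-yl)ethyl]bicyclo[3.2.0]hept-1(5)-en-2-one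
Conditions: DBU, CH2Cl2, 0 °C; short filtration, used at once
Reagents that add atoms: none
Why: E1cB β-elimination of the tertiary acetate through the C13 enolate gives the strained C9=C14 enone; a non-nucleophilic amidine avoids the deacetylation and retro-aldol (de Mayo) pathway. Both ring-fusion isomers of 9 converge on the single compound 10, whose only stereocentre is C8.

Step 6
Reactants: 10 (6R)-bis-enone
Product: 11 (5S,8R,9R,10S,14S)-16-nor-8,15:9,14-dicyclolabdane-6,13-dione
Conditions: SmI2 (2.5 equiv, added slowly), HMPA, THF (high dilution), −78 → 0 °C; then t-BuOH, H2O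
Reagents that add atoms: none
Why: Proposed new method: SmI2/HMPA transfers one electron to the strained, planar cyclobutene-fused cyclopentenone (the acylcyclohexene is twisted out of conjugation and harder to reduce), giving a samarium-bound enolate radical with spin at C9; C9 adds to C10 of the ring A enone and the resulting α-keto radical at C5 takes the second electron, so the net change is a hydrodimerisation of two enones, whose closest known reaction type is the SmI2-mediated or cathodic reductive cyclisation of tethered bis-enones and the hydrodimerisation of β,β-disubstituted enones, not yet shown for an acceptor with its carbonyl in the tether or for two fully substituted β-carbons. Ring B closes in the 6-endo-trig mode, favoured over 5-exo attack at C5 because only attack at C10 leaves a tertiary radical stabilised by the C6 carbonyl. C9 is set by C8: the two-atom tether C7–C6 reaches only the face of the cyclobutene that carries C7, so ring B is cis-fused to the four-membered ring. C10 is set by a chair-like closure with C1 equatorial and the C9–C14 bond axial; the competing chair places C15 axial and syn to the C10 methyl, and this preference is the least secure element of the step. C14 is protonated on the convex face because only a cis-fused bicyclo[3.2.0]heptanone is attainable, and C5 is protonated anti to the C10 methyl, which is also the thermodynamic trans-decalin. The step needs carbon–carbon coupling to outrun simple reduction of the radical anion, which is why the proton source is added only at the end and the reductant slowly.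

Step 7
Reactants: 11 tetracyclic 6,13-dione
Product: 12 8,15:9,14-dicyclolabd-13(16)-en-6-one (ring stereocentres as in 11)
Conditions: Ph3PCH3Br, KOtBu, THF, 0 °C → rt
Reagents that add atoms: methyltriphenylphosphonium bromide, C[P+](c1ccccc1)(c1ccccc1)c1ccccc1.[Br-]
Why: Wittig methylenation: the ylide reaches the cyclopentanone carbonyl C13 but not the C6 carbonyl, which is flanked by C5 (next to the gem-dimethyl carbon) and the neopentyl C7. C14 cannot epimerise because only the cis-fused bicycle is attainable.

Step 8
Reactants: 12 13-methylene ketone
Product: 13 (13S)-13-hydroxy-8,15:9,14-dicyclolabdan-6-one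
Conditions: Co(acac)2 (20 mol %), PhSiH3, O2 (1 atm), THF/i-PrOH, rt
Reagents that add atoms: dioxygen, O=O
Why: Mukaiyama hydration: cobalt-hydride hydrogen-atom transfer to the 1,1-disubstituted alkene, capture of the tertiary C13 radical by O2 and reduction of the peroxide by the silane, Markovnikov by radical stability. Oxygen should enter on the convex face of ring D, cis to H14 and away from the eclipsing C15 methylene, giving (13S) with the methyl on the concave face, the opposite of what methyl addition to the C13 ketone would give.

Step 9
Reactants: 13 13-hydroxy-6-ketone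
Product: 14 7ξ,13-dihydroxy-8,15:9,14-dicyclolabdan-6-one (C7 epimers)
Conditions: KN(SiMe3)2 (2.2 equiv), THF, −78 °C; 2-(phenylsulfonyl)-3-phenyloxaziridine; AcOH, −78 °C
Reagents that add atoms: 2-(phenylsulfonyl)-3-phenyloxaziridine, O=S(=O)(c1ccccc1)N1OC1c1ccccc1
Why: Kinetic enolate formation and oxidation with an N-sulfonyloxaziridine: the first equivalent of base takes the tertiary OH, the second removes a C7 proton in preference to the tertiary C5–H wedged between two quaternary carbons, and the enolate attacks the oxaziridine oxygen. The configuration at C7 is immaterial because C7 ends as the ketone.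

Step 10
Reactants: 14 7ξ,13-dihydroxy-6-ketone
Product: 15 7ξ,13-bis(triethylsilyloxy)-8,15:9,14-dicyclolabdan-6-one
Conditions: TESOTf (2.5 equiv), 2,6-lutidine, CH2Cl2, −78 → 0 °C
Reagents that add atoms: triethylsilyl trifluoromethanesulfonate, CC[Si](CC)(CC)OS(=O)(=O)C(F)(F)F
Why: Silylation of the secondary and the tertiary hydroxyl with a silyl triflate and a hindered pyridine base that is too weak to enolise the ketone. Both oxygens are masked so that only O6 is acylated in step 12.

Step 11
Reactants: 15 bis-silyl ether ketone
Product: 16 7ξ,13-bis(triethylsilyloxy)-8,15:9,14-dicyclolabdan-6β-ol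
Conditions: LiAlH4, Et2O, 0 °C → rt
Reagents that add atoms: none
Why: Hydride reduction of a hindered cyclohexanone: the β-face of C6 is closed by the axial methyls on C4, C8 and C10, so hydride arrives from the α-face and the new oxygen is pushed into the axial 6β position, (6S).

Step 12
Reactants: 16 6β-alcohol
Product: 17 6β-acetoxy-7ξ,13-bis(triethylsilyloxy)-8,15:9,14-dicyclolabdane
Conditions: Ac2O, DMAP (2 equiv), pyridine, 60 °C
Reagents that add atoms: acetic anhydride, CC(=O)OC(C)=O
Why: DMAP-catalysed acetylation (N-acetylpyridinium) applied with heat to an axial, 1,3-diaxially crowded secondary alcohol. The triethylsilyl ethers are stable here and no alkoxide is formed that could shift a silyl group from O7.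

Step 13
Reactants: 17 6β-acetate bis-silyl ether
Product: 18 6β-acetoxy-8,15:9,14-dicyclolabdane-7ξ,13-diol
Conditions: HF·pyridine, THF, 0 °C → rt
Reagents that add atoms: none
Why: Fluoride cleavage of both silyl ethers under mildly acidic conditions, chosen over basic fluoride so that the C6 acetate does not migrate to O7.

Step 14
Reactants: 18 6β-acetoxy-7ξ,13-diol
Product: 19 (5S,6S,8S,9S,10S,13S,14S)-6β-acetoxy-13-hydroxy-8,15:9,14-dicyclolabdan-7-one (CNP0330581.1)
Conditions: Dess–Martin periodinane, NaHCO3, CH2Cl2, 0 °C → rt; neutral work-up
Reagents that add atoms: none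
Why: Dess–Martin oxidation of the secondary C7 carbinol (either epimer) in buffered medium. The tertiary C13 alcohol is inert and the absence of base protects the epimerisable C6 of the α-acetoxy ketone.

## Compound list

1 | cyclopentane-1,3-dione | O=C1CCC(=O)C1 | starting material
2 | 3-oxocyclopent-1-en-1-yl acetate | CC(=O)OC1=CC(=O)CC1 | intermediate
3 | 3-chloro-2-methylprop-1-ene | C=C(C)CCl | starting material
4 | β-cyclocitral (2,6,6-trimethylcyclohex-1-ene-1-carbaldehyde) | CC1=C(C=O)C(C)(C)CCC1 | starting material
5 | 2-methylallylmagnesium chloride | CC(=C)C[Mg]Cl | intermediate (not isolated)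
6 | B-(2-methylallyl)diisopinocampheylborane, (+)-α-pinene series | CC(=C)CB([C@@H]1C[C@@H]2C[C@H]([C@H]1C)C2(C)C)[C@@H]1C[C@@H]2C[C@H]([C@H]1C)C2(C)C | intermediate (not isolated)
7 | (S)-3-methyl-1-(2,6,6-trimethylcyclohex-1-en-1-yl)but-3-en-1-ol | CC1=C([C@@H](O)CC(C)=C)C(C)(C)CCC1 | intermediate
8 | (6R)-5-acetoxy-6-[(2S)-2-hydroxy-2-(2,6,6-trimethylcyclohex-1-en-1-yl)ethyl]-6-methyl-cis-bicyclo[3.2.0]heptan-2-one, both cis ring-fusion isomers (C1 and C5 of the bicycle left open) | CC1=C([C@@H](O)C[C@@]2(C)CC3C2(OC(C)=O)CCC3=O)C(C)(C)CCC1 | intermediate
9 | (6R)-5-acetoxy-6-methyl-6-[2-oxo-2-(2,6,6-trimethylcyclohex-1-en-1-yl)ethyl]-cis-bicyclo[3.2.0]heptan-2-one, both cis ring-fusion isomers | CC1=C(C(=O)C[C@@]2(C)CC3C2(OC(C)=O)CCC3=O)C(C)(C)CCC1 | intermediate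
10 | (6R)-6-methyl-6-[2-oxo-2-(2,6,6-trimethylcyclohex-1-en-1-yl)ethyl]bicyclo[3.2.0]hept-1(5)-en-2-one | CC1=C(C(=O)C[C@@]2(C)CC3=C2CCC3=O)C(C)(C)CCC1 | intermediate
11 | (5S,8R,9R,10S,14S)-16-nor-8,15:9,14-dicyclolabdane-6,13-dione (5α-H; C17, C20, C11 β; C14, C15 α) | O=C1C[C@@]2(C)C[C@H]3[C@@]2(CCC3=O)[C@@]2(C)CCCC(C)(C)[C@H]12 | intermediate
12 | 8,15:9,14-dicyclolabd-13(16)-en-6-one, ring stereocentres as in 11 | O=C1C[C@@]2(C)C[C@H]3[C@@]2(CCC3=C)[C@@]2(C)CCCC(C)(C)[C@H]12 | intermediate
13 | (13S)-13-hydroxy-8,15:9,14-dicyclolabdan-6-one (OH cis to H14) | O=C1C[C@@]2(C)C[C@H]3[C@@]2(CC[C@]3(C)O)[C@@]2(C)CCCC(C)(C)[C@H]12 | intermediate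
14 | (13S)-7ξ,13-dihydroxy-8,15:9,14-dicyclolabdan-6-one, C7 epimers | O=C1C(O)[C@@]2(C)C[C@H]3[C@@]2(CC[C@]3(C)O)[C@@]2(C)CCCC(C)(C)[C@H]12 | intermediate
15 | (13S)-7ξ,13-bis(triethylsilyloxy)-8,15:9,14-dicyclolabdan-6-one | O=C1C(O[Si](CC)(CC)CC)[C@@]2(C)C[C@H]3[C@@]2(CC[C@]3(C)O[Si](CC)(CC)CC)[C@@]2(C)CCCC(C)(C)[C@H]12 | intermediate
16 | (6S,13S)-7ξ,13-bis(triethylsilyloxy)-8,15:9,14-dicyclolabdan-6β-ol | O[C@@H]1C(O[Si](CC)(CC)CC)[C@@]2(C)C[C@H]3[C@@]2(CC[C@]3(C)O[Si](CC)(CC)CC)[C@@]2(C)CCCC(C)(C)[C@H]12 | intermediate
17 | 6β-acetoxy-7ξ,13-bis(triethylsilyloxy)-8,15:9,14-dicyclolabdane | CC(=O)O[C@@H]1C(O[Si](CC)(CC)CC)[C@@]2(C)C[C@H]3[C@@]2(CC[C@]3(C)O[Si](CC)(CC)CC)[C@@]2(C)CCCC(C)(C)[C@H]12 | intermediate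
18 | 6β-acetoxy-8,15:9,14-dicyclolabdane-7ξ,13-diol | CC(=O)O[C@@H]1C(O)[C@@]2(C)C[C@H]3[C@@]2(CC[C@]3(C)O)[C@@]2(C)CCCC(C)(C)[C@H]12 | intermediate
19 | (5S,6S,8S,9S,10S,13S,14S)-6β-acetoxy-13-hydroxy-8,15:9,14-dicyclolabdan-7-one | CC(=O)O[C@@H]1C(=O)[C@@]2(C)C[C@H]3[C@@]2(CC[C@]3(C)O)[C@@]2(C)CCCC(C)(C)[C@H]12 | target

## Step count and least certain steps

Total: 14 steps. Longest linear sequence: 13 steps (steps 2–14, from 3 and 4); step 1 is a one-step side branch.

**Step 6 (key step, proposed new method).**
- What may go wrong: the enone radical anion may be reduced further and protonated, or dimerise, faster than it adds to a twisted, tetrasubstituted acceptor to form a bond between two quaternary carbons. The closure may also take the other facial course at C10.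
- Fallback, by known chemistry (hydrogen-atom-transfer Giese cyclisation with normal polarity): it sets out from 2 and 3 and returns at 11. α-Cyclocitral F1 (racemic at C5, which is corrected at the end) replaces 4 in step 2 and gives the homoallylic alcohol F2. Photocycloaddition with 2 and collection of the (6R) adducts gives the acetoxy ketone carbinol F3; oxidation gives the acetoxy diketone F4; elimination with triethylamine, mild enough not to conjugate the ring A alkene, gives the deconjugated enone F5. Fe(acac)3 and PhSiH3 in ethanol then deliver a hydrogen atom to C1 of the isolated C1=C10 alkene. The tertiary C10 radical adds 6-exo to C9 of the strained enone, the C14 radical is reduced and protonated, and base equilibration at C5 gives 11.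

**Step 3.**
- What may go wrong: partial head-to-head orientation and, above all, incomplete chromatographic resolution of the C8 epimers, because the labelling centre C6 is 1,3 to C8 and four head-to-tail isomers have to be sorted.
- Fallback: it sets out from 7 and returns at 10. Silylation gives the triethylsilyl ether F6 and irradiation with 2 gives the adduct mixture F7. DBU eliminates the C9 acetate from all ring-fusion isomers and gives the enone silyl ether F8, now only two diastereomers with a strong chromophore, from which the (6R) isomer is separated. HF·pyridine frees the enone carbinol F9, and immediate Dess–Martin oxidation gives 10.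

**Step 8.**
- What may go wrong: poor facial discrimination when the small O2 molecule captures the planar C13 radical, giving a mixture of C13 epimers.
- Fallback: it sets out from 12 and returns at 13. mCPBA, a bulkier reagent with the same convex-face preference, gives the spiro-epoxide F10. LiEt3BH opens it at the methylene carbon and at the same time reduces the C6 ketone to the diol F11. Dess–Martin oxidation of the secondary alcohol restores the ketone of 13.

**Step 12.**
- What may go wrong: very slow intermolecular acylation of the 6β-hydroxyl under three syn-axial methyl groups, with loss of silyl groups if the conditions are forced.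
- Fallback, by intramolecular acetyl delivery: it sets out from 14 and returns at 18 as its 7β-epimer. Benzyloxymethyl chloride and i-Pr2NEt protect O7, and catalytic KOtBu equilibrates C7 to the equatorial ether F12. LiAlH4 gives the 6β-alcohol F13, and hydrogenolysis over Pd(OH)2/C gives the triol F14 with a cis-6β,7β-diol. Trimethyl orthoacetate with acid forms the cyclic orthoacetate F15, whose hydrolysis in aqueous acetic acid opens to the axial 6β-acetate with the equatorial 7β-hydroxyl free.

## Further compounds

F1 | step 6 | α-cyclocitral (2,6,6-trimethylcyclohex-2-ene-1-carbaldehyde, racemic) | CC1=CCCC(C)(C)C1C=O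
F2 | step 6 | (1S)-3-methyl-1-(2,6,6-trimethylcyclohex-2-en-1-yl)but-3-en-1-ol, C5 epimers | CC1=CCCC(C)(C)C1[C@@H](O)CC(C)=C
F3 | step 6 | (6R)-5-acetoxy-6-[(2S)-2-hydroxy-2-(2,6,6-trimethylcyclohex-2-en-1-yl)ethyl]-6-methyl-cis-bicyclo[3.2.0]heptan-2-one, ring-fusion and C5 isomers | CC1=CCCC(C)(C)C1[C@@H](O)C[C@@]2(C)CC3C2(OC(C)=O)CCC3=O
F4 | step 6 | (6R)-5-acetoxy-6-methyl-6-[2-oxo-2-(2,6,6-trimethylcyclohex-2-en-1-yl)ethyl]-cis-bicyclo[3.2.0]heptan-2-one | CC1=CCCC(C)(C)C1C(=O)C[C@@]2(C)CC3C2(OC(C)=O)CCC3=O
F5 | step 6 | (6R)-6-methyl-6-[2-oxo-2-(2,6,6-trimethylcyclohex-2-en-1-yl)ethyl]bicyclo[3.2.0]hept-1(5)-en-2-one | CC1=CCCC(C)(C)C1C(=O)C[C@@]2(C)CC3=C2CCC3=O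
F6 | step 3 | triethylsilyl ether of 7 | CC1=C([C@@H](O[Si](CC)(CC)CC)CC(C)=C)C(C)(C)CCC1
F7 | step 3 | photoadducts of F6 with 2, all ring-fusion and C8 isomers | CC1=C([C@@H](O[Si](CC)(CC)CC)CC2(C)CC3C2(OC(C)=O)CCC3=O)C(C)(C)CCC1
F8 | step 3 | (6R)-6-methyl-6-[(2S)-2-(triethylsilyloxy)-2-(2,6,6-trimethylcyclohex-1-en-1-yl)ethyl]bicyclo[3.2.0]hept-1(5)-en-2-one | CC1=C([C@@H](O[Si](CC)(CC)CC)C[C@@]2(C)CC3=C2CCC3=O)C(C)(C)CCC1
F9 | step 3 | (6R)-6-[(2S)-2-hydroxy-2-(2,6,6-trimethylcyclohex-1-en-1-yl)ethyl]-6-methylbicyclo[3.2.0]hept-1(5)-en-2-one | CC1=C([C@@H](O)C[C@@]2(C)CC3=C2CCC3=O)C(C)(C)CCC1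
F10 | step 8 | 13,16-epoxy-8,15:9,14-dicyclolabdan-6-one, epoxide oxygen cis to H14 | O=C1C[C@@]2(C)C[C@H]3[C@@]2(CC[C@@]34CO4)[C@@]2(C)CCCC(C)(C)[C@H]12
F11 | step 8 | (13S)-8,15:9,14-dicyclolabdane-6β,13-diol | O[C@@H]1C[C@@]2(C)C[C@H]3[C@@]2(CC[C@]3(C)O)[C@@]2(C)CCCC(C)(C)[C@H]12
F12 | step 12 | (13S)-7β-(benzyloxymethoxy)-13-hydroxy-8,15:9,14-dicyclolabdan-6-one | O=C1[C@H](OCOCc4ccccc4)[C@@]2(C)C[C@H]3[C@@]2(CC[C@]3(C)O)[C@@]2(C)CCCC(C)(C)[C@H]12
F13 | step 12 | (13S)-7β-(benzyloxymethoxy)-8,15:9,14-dicyclolabdane-6β,13-diol | O[C@@H]1[C@H](OCOCc4ccccc4)[C@@]2(C)C[C@H]3[C@@]2(CC[C@]3(C)O)[C@@]2(C)CCCC(C)(C)[C@H]12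
F14 | step 12 | (13S)-8,15:9,14-dicyclolabdane-6β,7β,13-triol | O[C@@H]1[C@H](O)[C@@]2(C)C[C@H]3[C@@]2(CC[C@]3(C)O)[C@@]2(C)CCCC(C)(C)[C@H]12
F15 | step 12 | 6β,7β-O-(1-methoxyethylidene) cyclic orthoacetate of F14 | COC4(C)O[C@@H]1[C@H](O4)[C@@]2(C)C[C@H]3[C@@]2(CC[C@]3(C)O)[C@@]2(C)CCCC(C)(C)[C@H]12
A1 | alternative 1 | tetracyclic C15-diazo ketone with an extra carbonyl carbon between C8 and C15, 7-ketone, 13-triethylsilyl ether | C1C(=O)[C@@]2(C)C(=O)C(=[N+]=[N-])[C@H]3[C@@]2(CC[C@]3(C)O[Si](CC)(CC)CC)[C@@]2(C)CCCC(C)(C)[C@H]12
A2 | alternative 1 | tetracyclic 7-ketone with C15 methyl ester, 13-triethylsilyl ether | C1C(=O)[C@@]2(C)[C@@H](C(=O)OC)[C@H]3[C@@]2(CC[C@]3(C)O[Si](CC)(CC)CC)[C@@]2(C)CCCC(C)(C)[C@H]12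
A3 | alternative 2 | ring B-fused cyclobutene (C14=C15) with 7β-hydroxyl and a 3-oxobutyl chain on C9 | C1[C@H](O)[C@@]2(C)C=C[C@@]2(CCC(C)=O)[C@@]2(C)CCCC(C)(C)[C@H]12
A4 | alternative 2 | tetracyclic 7,13-diol | C1[C@H](O)[C@@]2(C)C[C@H]3[C@@]2(CC[C@]3(C)O)[C@@]2(C)CCCC(C)(C)[C@H]12
A5 | alternative 3 | ring B-fused cyclohepta-2,6-dienone (C9=C11, C12 carbonyl, C13=C14, 13-methyl), 7-tert-butyldimethylsilyl ether | C1[C@H](O[Si](C)(C)C(C)(C)C)[C@@]2(C)CC=C(C)C(=O)C=C2[C@@]2(C)CCCC(C)(C)[C@H]12
A6 | alternative 3 | tetracyclic 13-hydroxy-12-ketone, 7-tert-butyldimethylsilyl ether | C1[C@H](O[Si](C)(C)C(C)(C)C)[C@@]2(C)C[C@H]3[C@@]2(CC(=O)[C@]3(C)O)[C@@]2(C)CCCC(C)(C)[C@H]12
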